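The readings stem from a simulated flask with constants of no real substance; the scatter is artificial.

- Late in the beta, epsilon and eta runs the bis adduct stopped moving, so I read each run as a plateau: 47.0%, 28.6% and 39.4%. You hoped grey's hot finish would add bis adduct, but these plateaus were what I had to test that on.

| flask | substrate | reagent | capture agent | temperature | remark | time |
|---|---|---|---|---|---|---|
| beta | 0.053 M | 0.50 M | 0.020 M | 85 °C | run made earlier |  |
| epsilon | 0.11 M | 0.50 M | 0.020 M | 118 °C | run made earlier |  |
| eta | 0.18 M | 0.50 M | 0.020 M | 85 °C | run made earlier |  |
| amber | 0.060 M | 0.500 M | 0.0200 M |  | at 70 °C throughout | 20 min |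
| grey | 0.20 M | 0.500 M | 0.0200 M |  | at 70 °C until 4.0 min, from then on at 130 °C | 20 min |

beta run (percent of the substrate charged): time / min: bis adduct / % = 1.00: 41.3; 2.50: 47.1; 5.00: 47.6; 8.00: 47.5; 10.0: 45.6

epsilon run (percent of the substrate charged): time / s: bis adduct / % = 20.0: 30.0; 40.0: 28.8; 60.0: 27.7; 80.0: 28.8; 120: 27.7

eta run (percent of the substrate charged): time / min: bis adduct / % = 2.00: 39.6; 4.00: 39.6; 6.00: 37.9; 8.00: 39.8; 10.0: 39.9

(standard deviation of a reading: 1 percentage point)

* the flask that ends with the higher amount of bis adduct, in percent of the substrate charged, or "neither" when 2 percentage points or less lies between them (amber / grey / neither)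
* final bis adduct, as a percentage of the substrate charged, in amber
* final bis adduct, as a percentage of the substrate charged, in grey

- At 85 °C, the plateau of eta stood lower than that of beta, so loading costs bis adduct. A fixed charge of capture agent should weigh most on the dilute run, so I left capture out.
- I counted turnovers: each substrate takes one reagent to reach mono adduct and one more to reach bis adduct. That gave me [reagent] at mid-conversion, and I took the bis fraction as [reagent]/([reagent] + a).
- The readings gave a as 0.521 M in beta, 0.577 M in eta and 1.07 M in epsilon.
- Taking ln a as linear in 1/T, I drew one line from beta to epsilon and one from eta to epsilon, and their mean reached 0.389 M at 70 °C. This is the split concentration, the [reagent] at which mono adduct divides equally between bis adduct and side product, a selectivity factor in concentration units.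
- With about 1.50 reagent per substrate, I reckoned amber at 53.9% and grey at 47.4% at the split of 70 °C.
- Whatever reacted in grey after the change to 130 °C splits, on the same two lines, at 1.33 M, larger than the split concentration at 70 °C. So I marked my grey figure as too high. The lead of amber in my figures, 6.5 percentage points, was larger than the margin of 2 points, so I chose amber, against your hunch.
- The forecast named amber, with amber at 55% (51% to 59%) and grey at 45% (39% to 49%), and said of the fall of the plateaus with loading: “That fits reagent depletion altering the mono adduct's split between bis adduct and side product”.
- Amber ended at 55.1% and grey at 42.5%.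

    substrate + reagent → mono adduct (k = 0.0454 L mol⁻¹ s⁻¹, Ea = 76.0 kJ mol⁻¹)
    reagent + mono adduct → bis adduct (k = 0.0237 L mol⁻¹ s⁻¹, Ea = 83.0 kJ mol⁻¹)
    mono adduct → side product (k = 0.00821 s⁻¹, Ea = 108 kJ mol⁻¹)
    mono adduct + capture agent → trapped intermediate (k = 0.0115 L mol⁻¹ s⁻¹, Ea = 84.0 kJ mol⁻¹)
    (constants at 70 °C)

- After the change at 4.00 min, grey's bis adduct rose from 40.5% to 42.5% while its side product rose from 45.4% to 56.3%, and its trapped intermediate stood at 1.27%. Grey's bis share up to the change was 47.1%, and the split concentration at its mean [reagent] gives 48.3%. For the same flask as grey with 0.85 M of reagent, the split concentration gives 64.3%, and that flask ended at 63.1%.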